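## Analysis of the target

Target 18 is a 1,4-naphthoquinone. Ring B (C1–C4, C4a, C8a) is the quinone and carries the side chain at C2. Ring A (C5–C8) is benzenoid, with a methoxyl at C5, a free hydroxyl at C8 and hydrogen at C6 and C7. The side chain is a 4-methylpent-3-enyl unit whose first carbon, C1', bears the 3-methylbut-2-enoate oxygen. C1' is the only stereocentre and is (S) (O > C2 > C2'H2 > H), so the problem is one of absolute configuration only. The placement is unsymmetrical: C8–OH is peri to C1=O, the carbonyl next to the side chain, and C5–OMe is peri to C4=O. Because one oxygen is methylated there is no tautomeric equalisation of the two rings, and the two ring A oxygens must be placed unambiguously with respect to C2. The sensitive groups are: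
- the quinone (bases, nucleophiles, reductants);
- the C1' ester, which is allylic to the quinone double bond and sits on a carbon with a vinylogously acidic hydrogen;
- the trisubstituted alkene (acid-induced cyclisation onto the C1' oxygen);
- the conjugated acyl group (loss of conjugation under basic acylation).

The difficulty is the combination of four regiodefined oxygens on the naphthalene, a quinone that must form in ring B only, and a benzylic stereocentre that must survive organometallic and oxidative steps. The strategy rests on ring A: C5 with its methoxyl, the two CH carbons C6 and C7, and C8 with its hydroxyl are what a methoxycarbene carbon, an alkyne and a carbonyl ligand deliver when joined onto an arene at C4a and C8a.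

## Retrosynthetic reasoning

**18 ⇒ 17.** The acetyl–oxygen bond at C8 is cut last. Until then the C8 oxygen must be masked in a form that keeps ring A out of the quinone-forming oxidation and still comes off a quinone without harming the C1' ester. An aryl acetate peri to a quinone carbonyl is an activated ester, so the forward step needs only a brief, weakly basic alcoholysis.

**17 ⇒ 16.** The carbonyls at C1 and C4 go back to the two methyl ethers of a 1,4-dimethoxy ring B. Ring B is the only ring with two ether oxygens in a para relation; ring A has one ether and one ester. The forward reaction is an oxidative demethylation by a cerium oxidant in its tetravalent state, which must leave the C1' ester, the alkene and the acetate alone.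

**16 ⇒ 14 + 15; 14 ⇒ 13.** The acyl–oxygen bond of the side-chain ester is cut to give carbinol 14 and acid 15. The ester goes in after all organometallic chemistry, which it would not survive, and before the oxidation, so that the quinone stage stays short. The acylation takes place at oxygen, so C1' is not at stake; it only has to avoid moving the double bond of 15 out of conjugation. Carbinol 14 comes from silyl ether 13 by fluoride.

**13 ⇒ 12 ⇒ 11.** Acetate 13 is made from naphthol 12, and 12 from boronate 11 by replacing boron with hydrogen. Boron is only a handle that makes the two-carbon alkyne unit easy to handle. It is removed directly after the ring synthesis, while the ring is electron-rich and the neighbouring hydroxyl is free, which is when the C–B bond is most labile. Acetylation follows at once because the free 4-methoxynaphthol is the most easily oxidised part of the molecule.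

**11 ⇒ 9 + 10.** This is the key disconnection. Three bonds of ring A are cut together: C5–C6, C7–C8 and C8–C8a. C5 with its methoxyl goes back to the carbene carbon of 9, C6 and C7 to alkyne 10, and C8 with its hydroxyl to a carbonyl ligand of chromium. Here one reaction closes a ring and delivers two differentiated oxygens, with no demand on the orientation of the alkyne. Cutting ring B in the same way would put the oxygenated C1' next to the reacting alkyne. The gain is that everything else in 9 sits on a simple benzene ring. The peri relations C5–OMe/C4 and C8–OH/C1 follow from the carbene carbon being para to the side chain. The forward reaction has to close onto the one free ortho carbon of the arene.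

**9 ⇒ 5 + 6.** The bond between the arene carbon C4a and the carbene carbon C5 is cut. Aryl bromide 5 supplies the arene and 6 supplies both the metal and the carbene carbon; the acyl oxygen is then methylated. The bromine of 5 encodes the regiochemistry, since it is para to the side chain.

**5 ⇒ 4 ⇒ 3 ⇒ 1.** Silyl ether 5 comes from carbinol 4. Carbinol 4 comes from homoallylic alcohol 3 by cutting C3'=C4' (olefin metathesis, the isopropylidene end coming from a simple trisubstituted olefin). Alcohol 3 comes from aldehyde 1 by cutting C1'–C2', an allyl addition under control of a chiral allylborane, which creates the stereocentre. A prenyl nucleophile is not added directly, because such allylic metal reagents react at their substituted end and would give the branched isomer. Aldehyde 1 is commercial and already has the bromine and both methoxyls in place.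

## Alternatives that were turned down

**Alternative 1:** Ring A from a furan and an aryne.
- Disconnection: C4a–C5 and C8a–C8. The four carbons and both oxygens of ring A come from 2-methoxyfuran (A1).
- Forward key step: fluoride releases the aryne of ring B across C4a–C8a from a silyl/triflate pair. It adds A1, and the oxygen-bridged adduct opens to naphthol A2, which already carries the complete side chain with its ester.
- For: the step is metal-free and mild, and it tolerates the ester and the stereocentre. Nothing but ring B oxidation would remain. On functional-group tolerance and on the number of steps after the key step it is stronger than the chosen route.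
- Against: the orientation of A1 depends only on the polarisation of the aryne by the single oxygen at C4. That bias points the right way but is not enforced by structure, and the wrong orientation exchanges C5–OMe and C8–OH. In A2 ring B has an oxygen at C4 only and C1 is a CH. The quinone would therefore have to be made by oxidising a naphthol para position while ring A, a free 4-methoxynaphthol, is the more oxidisable ring. The aryne precursor, a tetrasubstituted arene with the chiral chain, also takes longer to make than 9.
- Comparison: the chosen route fixes the regiochemistry by the substitution of the arene. Its ring B arrives at the hydroquinone dimethyl ether level, so the final oxidation is selective once C8–O is acylated.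

**Alternative 2:** Ring B closed by ring-closing metathesis at C2–C3.
- Disconnection: the C2=C3 double bond. Ring A carries a vinyl carbinol arm on C4a (C4, C3) and a carbinol arm on C8a (C1) with a 1,1-disubstituted alkene at C2.
- Forward key step: a ruthenium alkylidene joins the two alkenes with loss of a volatile olefin and gives diol A3 as carbinol epimers. Both carbinols are then oxidised to the quinone.
- For: ring A is bought with its two oxygens already different, so there is no regiochemical question. The metal is catalytic and the epimers do not matter. On certainty of the ring A pattern and on avoiding stoichiometric chromium it is stronger.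
- Against: the ring alkene is trisubstituted and its substituted carbon carries a bulky α-silyloxy branch, a slow metathesis partner. The side-chain alkene is a second metathesis site. The precursor needs two different carbonyl additions ortho to each other, plus a separately made alkenyl-metal fragment that carries the stereocentre. A3 is a doubly benzylic, allylic 1,4-diol that aromatises by loss of water to a naphthol, a dead end, unless both oxidations are faster.
- Comparison: the chosen route forms ring A and its oxygenation in one step from a four-step precursor, and never passes through a non-aromatic diol.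

**Alternative 3:** Benzannulation that builds ring B from a chiral propargylic ester.
- Disconnection: C3–C4, C1–C2 and C1–C8a. The carbene carbon of a ring A aryl(methoxy)carbene complex of chromium becomes C4, alkyne A4 supplies C3 and C2, and a carbonyl ligand supplies C1.
- Forward key step: heating the carbene complex with A4 gives naphthol A5. The substituted alkyne carbon ends next to C1–OH.
- For: this is the most convergent plan. The stereocentre and the ester come on a small fragment, and A5 needs only one oxidation and one desilylation to reach 18. On step count and convergence it is clearly stronger than the chosen route.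
- Against: the alkyne has a carboxylate leaving group on its propargylic carbon. After insertion that carbon lies next to the chromium-bound carbene and ketene, and after ring closure it is benzylic and ortho to a free hydroxyl on an electron-rich ring. Loss of the carboxylate to an ortho-quinone methide would destroy the ester and the stereocentre together. Ring closure must also take place next to the bulky silyloxy group.
- Comparison: the chosen route spends about four more steps after the key step. In exchange the stereocentre is a silyl ether para to the carbene, far from chromium and from any ortho hydroxyl, and the orientation of the alkyne is irrelevant.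

Key step: step 5

Remark: the stereocentre is (S) in 18 and in every intermediate, because the ring carbon attached to C1' always ranks second after oxygen. Atom numbers in the text are those of the naphthoquinone 18.

## Route

Step 1
Reactants: 1 4-bromo-2,5-dimethoxybenzaldehyde
Product: 3 (S)-1-(4-bromo-2,5-dimethoxyphenyl)but-3-en-1-ol, via borinate ester 2 (not isolated)
Conditions: (−)-Ipc2BOMe, allylMgBr, Et2O, −78 °C to rt; then 1, −78 °C; then NaOH, H2O2, 0 °C to rt
Reagents that add atoms: allylmagnesium bromide, C=CC[Mg]Br
Why: Brown allylboration: (−)-Ipc2BOMe (the enantiomer made from (+)-α-pinene) and allylMgBr form the B-allyl borane, which adds to the aldehyde through a closed chair transition state. With these isopinocampheyl groups the allyl group goes to the Si face, which is the (S) carbinol for an aryl aldehyde; oxidative work-up cleaves borinate 2.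

Step 2
Reactants: 3 (S)-1-(4-bromo-2,5-dimethoxyphenyl)but-3-en-1-ol
Product: 4 (S)-1-(4-bromo-2,5-dimethoxyphenyl)-4-methylpent-3-en-1-ol
Conditions: second-generation Grubbs catalyst (H2IMes)(PCy3)Cl2Ru=CHPh (3 mol %), 2-methylbut-2-ene/CH2Cl2, 40 °C, sealed vessel
Reagents that add atoms: 2-methylbut-2-ene, CC=C(C)C
Why: Olefin cross-metathesis: the terminal alkene exchanges its methylene for the isopropylidene group of the olefin used in large excess and propene escapes. The free hydroxyl and the aryl bromide are tolerated by the ruthenium carbene, and C1' is not involved.

Step 3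
Reactants: 4 (S)-1-(4-bromo-2,5-dimethoxyphenyl)-4-methylpent-3-en-1-ol
Product: 5 (S)-[1-(4-bromo-2,5-dimethoxyphenyl)-4-methylpent-3-enyloxy](tert-butyl)dimethylsilane
Conditions: TBSCl, imidazole, DMF, rt
Reagents that add atoms: tert-butyldimethylsilyl chloride, CC(C)(C)[Si](C)(C)Cl
Why: Imidazole-promoted silylation of the secondary benzylic alcohol. The silyl ether should survive tert-butyllithium, the chromium acylate, the benzannulation and the iridium step, and is later removed by fluoride; no bond to C1' is broken.

Step 4
Reactants: 5 (S)-[1-(4-bromo-2,5-dimethoxyphenyl)-4-methylpent-3-enyloxy](tert-butyl)dimethylsilane; 6 chromium hexacarbonyl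
Product: 9 pentacarbonyl{methoxy[4-((S)-1-(tert-butyldimethylsilyloxy)-4-methylpent-3-enyl)-2,5-dimethoxyphenyl]methylidene}chromium, via aryllithium 7 (not isolated), via lithium acylchromate 8 (not isolated)
Conditions: t-BuLi (2 equiv), Et2O, −78 °C; Cr(CO)6, −78 °C to rt; then MeOTf, CH2Cl2, 0 °C to rt
Reagents that add atoms: methyl trifluoromethanesulfonate, COS(=O)(=O)C(F)(F)F
Why: Fischer carbene synthesis: bromine–lithium exchange (the second equivalent of t-BuLi destroys the tert-butyl bromide formed), addition of aryllithium 7 to a carbonyl ligand of 6 to give acylchromate 8, and O-methylation of 8 by the hard electrophile. The exchange is much faster than any deprotonation, and the silyl ether and the alkene are inert.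

Step 5
Reactants: 9 pentacarbonyl{methoxy[4-((S)-1-(tert-butyldimethylsilyloxy)-4-methylpent-3-enyl)-2,5-dimethoxyphenyl]methylidene}chromium; 10 2-ethynyl-4,4,5,5-tetramethyl-1,3,2-dioxaborolane
Product: 11 (S)-7-[1-(tert-butyldimethylsilyloxy)-4-methylpent-3-enyl]-4,5,8-trimethoxy-2-(4,4,5,5-tetramethyl-1,3,2-dioxaborolan-2-yl)naphthalen-1-ol
Conditions: 10 (2 equiv), THF, 45–50 °C, argon; then concentration and rapid chromatography
Reagents that add atoms: none
Why: Dötz benzannulation of an aryl(methoxy)carbene complex of zerovalent chromium with an alkynylboronate, a known pairing. Thermal loss of one carbonyl ligand from 9 opens a site for 10, which inserts into the chromium–carbene bond; insertion of a second carbonyl ligand then gives a chromium-bound dienylketene. Ring A closes by 6π electrocyclization of this ketene onto the free ortho carbon of the arene (the future C8a), a six-membered closure of the formal [3+2+1] type, and tautomerization of the cyclohexadienone gives the naphthol. The new bonds are C5–C6, C7–C8 and C8–C8a; the carbene methoxyl becomes the C5 methyl ether and the inserted carbonyl the free C8 hydroxyl, so the two ring A oxygens arrive differentiated. No stereocentre is formed, and the existing one is a silyl ether para to the reacting carbon with no leaving group, so it is not at risk. The selectivity that matters is the site of closure, which is fixed because the other ortho carbon carries a methoxyl and cannot aromatize. The orientation of the alkyne (boron next to the hydroxyl carbon is expected for the bulkier end) has no consequence, since step 6 replaces boron by hydrogen. The remote trisubstituted alkene is not a partner for the carbene at this temperature.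

Step 6
Reactants: 11 (S)-7-[1-(tert-butyldimethylsilyloxy)-4-methylpent-3-enyl]-4,5,8-trimethoxy-2-(4,4,5,5-tetramethyl-1,3,2-dioxaborolan-2-yl)naphthalen-1-ol
Product: 12 (S)-7-[1-(tert-butyldimethylsilyloxy)-4-methylpent-3-enyl]-4,5,8-trimethoxynaphthalen-1-ol
Conditions: [Ir(OMe)(cod)]2 (3 mol %), MeOH/THF, 55 °C, argon
Reagents that add atoms: none
Why: Iridium-catalysed protodeboronation of an aryl pinacol boronate: the iridium methoxide transmetalates with the C–B bond and the aryl–iridium bond is protonated by methanol. The boronate sits on a very electron-rich ring next to a free hydroxyl, which makes this C–B bond especially labile, and the neutral medium spares the silyl ether, the alkene and C1'. The crude naphthol is used at once in step 7.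

Step 7
Reactants: 12 (S)-7-[1-(tert-butyldimethylsilyloxy)-4-methylpent-3-enyl]-4,5,8-trimethoxynaphthalen-1-ol
Product: 13 (S)-7-[1-(tert-butyldimethylsilyloxy)-4-methylpent-3-enyl]-4,5,8-trimethoxynaphthalen-1-yl acetate
Conditions: Ac2O, pyridine, DMAP (cat.), CH2Cl2, 0 °C to rt
Reagents that add atoms: acetic anhydride, CC(=O)OC(C)=O
Why: Pyridine/DMAP-catalysed O-acetylation of the naphthol. The acetate protects the oxidisable 4-methoxynaphthol and makes ring A the electron-poorer ring, which is what directs the oxidation of step 10 to ring B.

Step 8
Reactants: 13 (S)-7-[1-(tert-butyldimethylsilyloxy)-4-methylpent-3-enyl]-4,5,8-trimethoxynaphthalen-1-yl acetate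
Product: 14 (S)-7-(1-hydroxy-4-methylpent-3-enyl)-4,5,8-trimethoxynaphthalen-1-yl acetate
Conditions: HF·pyridine, pyridine, THF, 0 °C to rt
Reagents that add atoms: none
Why: Fluoride-induced cleavage of the Si–O bond. Buffered HF·pyridine is not basic enough to cleave or shift the aryl acetate and not acidic enough to ionise the benzylic C1'–O bond or protonate the alkene, so the configuration is kept.

Step 9
Reactants: 14 (S)-7-(1-hydroxy-4-methylpent-3-enyl)-4,5,8-trimethoxynaphthalen-1-yl acetate; 15 3-methylbut-2-enoic acid
Product: 16 (S)-1-(8-acetoxy-1,4,5-trimethoxynaphthalen-2-yl)-4-methylpent-3-enyl 3-methylbut-2-enoate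
Conditions: DCC, DMAP (cat.), CH2Cl2, 0 °C to rt
Reagents that add atoms: none
Why: Steglich esterification: the carbodiimide activates acid 15 and DMAP transfers the acyl group to the secondary hydroxyl. The C1'–O bond is not broken, so the (S) configuration is retained; low temperature and catalytic DMAP limit loss of conjugation in the acyl group and acetyl transfer from the phenol.

Step 10
Reactants: 16 (S)-1-(8-acetoxy-1,4,5-trimethoxynaphthalen-2-yl)-4-methylpent-3-enyl 3-methylbut-2-enoate
Product: 17 (S)-1-(8-acetoxy-5-methoxy-1,4-dioxo-1,4-dihydronaphthalen-2-yl)-4-methylpent-3-enyl 3-methylbut-2-enoate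
Conditions: (NH4)2Ce(NO3)6 (2.5 equiv), MeCN/H2O, 0 °C
Reagents that add atoms: water, O
Why: Oxidative demethylation of a 1,4-dimethoxyarene: tetravalent cerium removes an electron from the electron-rich ring B, water adds at the methoxyl-bearing carbons C1 and C4, and two molecules of methanol are lost. Ring A cannot become a quinone without losing the acetyl group and is deactivated by it, so only ring B should be oxidised. The ester, the alkene and C1' should be untouched in the few minutes at 0 °C.

Step 11
Reactants: 17 (S)-1-(8-acetoxy-5-methoxy-1,4-dioxo-1,4-dihydronaphthalen-2-yl)-4-methylpent-3-enyl 3-methylbut-2-enoate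
Product: 18 (S)-1-(8-hydroxy-5-methoxy-1,4-dioxo-1,4-dihydronaphthalen-2-yl)-4-methylpent-3-enyl 3-methylbut-2-enoate
Conditions: K2CO3 (1 equiv), MeOH, 0 °C, short reaction time, argon; then AcOH
Reagents that add atoms: none
Why: Carbonate-mediated methanolysis of an aryl acetate. The leaving group is a phenoxide stabilised by the peri quinone carbonyl, so this ester should be cleaved much faster than the hindered, conjugated secondary ester at C1'. Short exposure at 0 °C protects the quinone and the stereocentre, and acidification returns phenol 18, the target.

## Compound list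

1 | 4-bromo-2,5-dimethoxybenzaldehyde | COc1cc(C=O)c(OC)cc1Br | starting material
2 | (S)-1-(4-bromo-2,5-dimethoxyphenyl)but-3-enyl bis[(1R,2S,3R,5R)-2,6,6-trimethylbicyclo[3.1.1]hept-3-yl]borinate | COc1cc([C@H](CC=C)OB([C@@H]2C[C@@H]3C[C@H]([C@H]2C)C3(C)C)[C@@H]2C[C@@H]3C[C@H]([C@H]2C)C3(C)C)c(OC)cc1Br | intermediate
3 | (S)-1-(4-bromo-2,5-dimethoxyphenyl)but-3-en-1-ol | COc1cc([C@H](CC=C)O)c(OC)cc1Br | intermediate
4 | (S)-1-(4-bromo-2,5-dimethoxyphenyl)-4-methylpent-3-en-1-ol | COc1cc([C@H](CC=C(C)C)O)c(OC)cc1Br | intermediate
5 | (S)-[1-(4-bromo-2,5-dimethoxyphenyl)-4-methylpent-3-enyloxy](tert-butyl)dimethylsilane | COc1cc([C@H](CC=C(C)C)O[Si](C)(C)C(C)(C)C)c(OC)cc1Br | intermediate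
6 | chromium hexacarbonyl | O=C=[Cr](=C=O)(=C=O)(=C=O)(=C=O)=C=O | starting material
7 | {4-[(S)-1-(tert-butyldimethylsilyloxy)-4-methylpent-3-enyl]-2,5-dimethoxyphenyl}lithium | COc1cc([C@H](CC=C(C)C)O[Si](C)(C)C(C)(C)C)c(OC)cc1[Li] | intermediate
8 | lithium pentacarbonyl({4-[(S)-1-(tert-butyldimethylsilyloxy)-4-methylpent-3-enyl]-2,5-dimethoxyphenyl}(oxido)methylidene)chromate | [Li+].[O-]C(c1cc(OC)c([C@H](CC=C(C)C)O[Si](C)(C)C(C)(C)C)cc1OC)=[Cr](=C=O)(=C=O)(=C=O)(=C=O)=C=O | intermediate
9 | pentacarbonyl{methoxy[4-((S)-1-(tert-butyldimethylsilyloxy)-4-methylpent-3-enyl)-2,5-dimethoxyphenyl]methylidene}chromium | COC(c1cc(OC)c([C@H](CC=C(C)C)O[Si](C)(C)C(C)(C)C)cc1OC)=[Cr](=C=O)(=C=O)(=C=O)(=C=O)=C=O | intermediate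
10 | 2-ethynyl-4,4,5,5-tetramethyl-1,3,2-dioxaborolane | C#CB1OC(C)(C)C(C)(C)O1 | starting material
11 | (S)-7-[1-(tert-butyldimethylsilyloxy)-4-methylpent-3-enyl]-4,5,8-trimethoxy-2-(4,4,5,5-tetramethyl-1,3,2-dioxaborolan-2-yl)naphthalen-1-ol | COc1cc(B3OC(C)(C)C(C)(C)O3)c(O)c2c(OC)c([C@H](CC=C(C)C)O[Si](C)(C)C(C)(C)C)cc(OC)c12 | intermediate
12 | (S)-7-[1-(tert-butyldimethylsilyloxy)-4-methylpent-3-enyl]-4,5,8-trimethoxynaphthalen-1-ol | COc1ccc(O)c2c(OC)c([C@H](CC=C(C)C)O[Si](C)(C)C(C)(C)C)cc(OC)c12 | intermediate
13 | (S)-7-[1-(tert-butyldimethylsilyloxy)-4-methylpent-3-enyl]-4,5,8-trimethoxynaphthalen-1-yl acetate | COc1ccc(OC(C)=O)c2c(OC)c([C@H](CC=C(C)C)O[Si](C)(C)C(C)(C)C)cc(OC)c12 | intermediate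
14 | (S)-7-(1-hydroxy-4-methylpent-3-enyl)-4,5,8-trimethoxynaphthalen-1-yl acetate | COc1ccc(OC(C)=O)c2c(OC)c([C@H](CC=C(C)C)O)cc(OC)c12 | intermediate
15 | 3-methylbut-2-enoic acid | CC(C)=CC(=O)O | starting material
16 | (S)-1-(8-acetoxy-1,4,5-trimethoxynaphthalen-2-yl)-4-methylpent-3-enyl 3-methylbut-2-enoate | COc1ccc(OC(C)=O)c2c(OC)c([C@H](CC=C(C)C)OC(=O)C=C(C)C)cc(OC)c12 | intermediate
17 | (S)-1-(8-acetoxy-5-methoxy-1,4-dioxo-1,4-dihydronaphthalen-2-yl)-4-methylpent-3-enyl 3-methylbut-2-enoate | COc1ccc(OC(C)=O)c2c1C(=O)C=C([C@H](CC=C(C)C)OC(=O)C=C(C)C)C2=O | intermediate
18 | (S)-1-(8-hydroxy-5-methoxy-1,4-dioxo-1,4-dihydronaphthalen-2-yl)-4-methylpent-3-enyl 3-methylbut-2-enoate | COc1ccc(O)c2c1C(=O)C=C([C@H](CC=C(C)C)OC(=O)C=C(C)C)C2=O | target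

## Step count and risk

Total: 11 steps. Longest linear sequence: 11 steps, from 1 to 18; compounds 6, 10 and 15 are bought.

**Step 5 (key step).** The terminal alkynylboronate may oligomerise or insert twice before carbonyl insertion. The vinylcarbene stage may be diverted to products formed without carbonyl insertion. The electron-rich naphthol may be oxidised during isolation. Fallback: from 9, the benzannulation is run with trimethylsilylacetylene, a robust silylalkyne, in THF at 50 °C. This should give (S)-7-[1-(tert-butyldimethylsilyloxy)-4-methylpent-3-enyl]-4,5,8-trimethoxy-2-(trimethylsilyl)naphthalen-1-ol F1. Brief treatment with CF3CO2H in CH2Cl2 at low temperature then removes silicon by ipso-protonation next to the hydroxyl. The route is rejoined at 12 and step 6 is not needed.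

**Step 6.** Transmetalation from the hindered, hydrogen-bonded ortho-hydroxy boronate may be slow, and the free naphthol may be oxidised while warm. Fallback: from 11, the pinacol group is exchanged onto methylboronic acid in acetone/dilute aqueous HCl. This should give (S)-{7-[1-(tert-butyldimethylsilyloxy)-4-methylpent-3-enyl]-1-hydroxy-4,5,8-trimethoxynaphthalen-2-yl}boronic acid F2. Heating F2 in wet DMSO under argon should remove boron by the metal-free, hydroxyl-assisted protodeboronation of ortho-hydroxyarylboronic acids. The route is rejoined at 12.

**Step 10.** The benzylic ester may be lost by solvolysis from the arene radical cation, or oxidation may take place on ring A with loss of the acetyl group. Fallback: from 14, the oxidation with (NH4)2Ce(NO3)6 in MeCN/H2O is done before the ester is in place. This should give (S)-7-(1-hydroxy-4-methylpent-3-enyl)-4-methoxy-5,8-dioxo-5,8-dihydronaphthalen-1-yl acetate F3. The side-chain hydroxyl of F3 is then esterified with 15 (DCC, catalytic DMAP, CH2Cl2, 0 °C). The route is rejoined at 17.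

**Step 11.** Methanolysis of the side-chain ester, conjugate addition of methoxide at C3 of the quinone, or loss of configuration through vinylogous enolisation at C1' may compete with cleavage of the acetate. Fallback: the acetate is removed before the side-chain ester exists. From 13, oxidation with (NH4)2Ce(NO3)6 should give (S)-7-[1-(tert-butyldimethylsilyloxy)-4-methylpent-3-enyl]-4-methoxy-5,8-dioxo-5,8-dihydronaphthalen-1-yl acetate F4. K2CO3 in MeOH at 0 °C then gives (S)-2-[1-(tert-butyldimethylsilyloxy)-4-methylpent-3-enyl]-8-hydroxy-5-methoxynaphthalene-1,4-dione F5. HF·pyridine then gives (S)-8-hydroxy-2-(1-hydroxy-4-methylpent-3-enyl)-5-methoxynaphthalene-1,4-dione F6. Esterification of F6 with 15 (DCC, catalytic DMAP) should take place at the side-chain hydroxyl only, because the C8 hydroxyl is tied up in a hydrogen bond to C1=O. The route is rejoined at 18.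

## Further compounds

F1 | step 5 | (S)-7-[1-(tert-butyldimethylsilyloxy)-4-methylpent-3-enyl]-4,5,8-trimethoxy-2-(trimethylsilyl)naphthalen-1-ol | COc1cc([Si](C)(C)C)c(O)c2c(OC)c([C@H](CC=C(C)C)O[Si](C)(C)C(C)(C)C)cc(OC)c12
F2 | step 6 | (S)-{7-[1-(tert-butyldimethylsilyloxy)-4-methylpent-3-enyl]-1-hydroxy-4,5,8-trimethoxynaphthalen-2-yl}boronic acid | COc1cc(B(O)O)c(O)c2c(OC)c([C@H](CC=C(C)C)O[Si](C)(C)C(C)(C)C)cc(OC)c12
F3 | step 10 | (S)-7-(1-hydroxy-4-methylpent-3-enyl)-4-methoxy-5,8-dioxo-5,8-dihydronaphthalen-1-yl acetate | COc1ccc(OC(C)=O)c2c1C(=O)C=C([C@H](CC=C(C)C)O)C2=O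
F4 | step 11 | (S)-7-[1-(tert-butyldimethylsilyloxy)-4-methylpent-3-enyl]-4-methoxy-5,8-dioxo-5,8-dihydronaphthalen-1-yl acetate | COc1ccc(OC(C)=O)c2c1C(=O)C=C([C@H](CC=C(C)C)O[Si](C)(C)C(C)(C)C)C2=O
F5 | step 11 | (S)-2-[1-(tert-butyldimethylsilyloxy)-4-methylpent-3-enyl]-8-hydroxy-5-methoxynaphthalene-1,4-dione | COc1ccc(O)c2c1C(=O)C=C([C@H](CC=C(C)C)O[Si](C)(C)C(C)(C)C)C2=O
F6 | step 11 | (S)-8-hydroxy-2-(1-hydroxy-4-methylpent-3-enyl)-5-methoxynaphthalene-1,4-dione | COc1ccc(O)c2c1C(=O)C=C([C@H](CC=C(C)C)O)C2=O
A1 | alternative 1 | 2-methoxyfuran | COc1ccco1
A2 | alternative 1 | (S)-1-[8-hydroxy-5-methoxy-4-(methoxymethoxy)naphthalen-2-yl]-4-methylpent-3-enyl 3-methylbut-2-enoate | COCOc1cc([C@H](CC=C(C)C)OC(=O)C=C(C)C)cc2c(O)ccc(OC)c12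
A3 | alternative 2 | 2-[(S)-1-(tert-butyldimethylsilyloxy)-4-methylpent-3-enyl]-5-methoxy-8-(methoxymethoxy)-1,4-dihydronaphthalene-1,4-diol (carbinol epimers) | COc1ccc(OCOC)c2c1C(O)C=C([C@H](CC=C(C)C)O[Si](C)(C)C(C)(C)C)C2O
A4 | alternative 3 | (S)-6-methylhept-5-en-1-yn-3-yl 3-methylbut-2-enoate | C#C[C@H](CC=C(C)C)OC(=O)C=C(C)C
A5 | alternative 3 | (S)-1-[1-hydroxy-4,5-dimethoxy-8-(triisopropylsilyloxy)naphthalen-2-yl]-4-methylpent-3-enyl 3-methylbut-2-enoate | COc1ccc(O[Si](C(C)C)(C(C)C)C(C)C)c2c(O)c([C@H](CC=C(C)C)OC(=O)C=C(C)C)cc(OC)c12
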